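**Plan**
- Retrosynthesis: the prenyl bonds at C6 and C8 are cut first (aryl bromide plus prenylstannane, the bromines coming from C–H ortho to the 7-OH). Ring C is then cut at O1–C8a and C4–C4a in one operation, leaving a ring A aryne (C4a≡C8a) and an open-chain (S)-β-oxy acid derivative.
- Enabling feature: in ring C the ether oxygen O1 and the acyl carbon C4 sit on the adjacent ring A carbons C8a and C4a and are linked 1,3 through C2–C3. An ortho O/acyl pair is the imprint of nucleophile-then-electrophile addition across an aryne, and the chain O1–C2–C3–C4 is a β-oxido amide that carries both partners.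
- Forward: the side chain (transfer hydrogenation, Weinreb amide, O-silylation) and the aryne precursor (dibromination, retro-Brook/triflation) are made separately. The key step joins them and closes ring C onto ring A; hydrogenolysis, ring A dibromination and twofold Stille prenylation finish the route.
- Helpers: a bromine at C5 steers the alkoxide to C8a and a benzyl group masks O7; both leave in one hydrogenolysis. The N-methoxy-N-methyl amide keeps the C4 ketone masked until work-up.
- Stereochemistry: the only stereocentre, C2 (S), is set by catalyst control in step 1, and its C–O bond is never broken afterwards.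

Key step: step 6

Assumption: RuCl(p-cymene)[(S,S)-TsDPEN] is taken to reduce the aryl ketone of 1 with the same facial sense as acetophenone, which gives the (S)-carbinol; if the sense proved opposite, RuCl(p-cymene)[(R,R)-TsDPEN] would be used.

**Step 1**
Reactants: 1 ethyl 3-(4-methoxyphenyl)-3-oxopropanoate
Product: 2 ethyl (3S)-3-hydroxy-3-(4-methoxyphenyl)propanoate
Conditions: RuCl(p-cymene)[(S,S)-TsDPEN] (1 mol %), HCO2H/Et3N (5:2), 30 °C
Reagents that add atoms: none
Why: Noyori–Ikariya asymmetric transfer hydrogenation of an aryl ketone, in which the concerted hydride/proton transfer from the chiral hydride complex RuH(p-cymene)[(S,S)-TsDPEN] is directed to one face by the aryl/arene contact and should set the (S) carbinol centre (the later C2).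

**Step 2**
Reactants: 2 ethyl (3S)-3-hydroxy-3-(4-methoxyphenyl)propanoate
Product: 3 (3S)-3-hydroxy-N-methoxy-3-(4-methoxyphenyl)-N-methylpropanamide
Conditions: MeNH(OMe)·HCl, i-PrMgCl, THF, −20 to 0 °C; aq NH4Cl
Reagents that add atoms: N,O-dimethylhydroxylamine hydrochloride, CNOC.Cl
Why: Weinreb amide formation by aminolysis of the ester with the chloromagnesium amide of N,O-dimethylhydroxylamine, which should proceed on the magnesium alkoxide of the β-hydroxy ester at low temperature without touching the carbinol centre.

**Step 3**
Reactants: 3 (3S)-3-hydroxy-N-methoxy-3-(4-methoxyphenyl)-N-methylpropanamide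
Product: 4 (3S)-N-methoxy-3-(4-methoxyphenyl)-N-methyl-3-[(trimethylsilyl)oxy]propanamide
Conditions: 1-(trimethylsilyl)imidazole, CH2Cl2, 0 °C to rt
Reagents that add atoms: 1-(trimethylsilyl)imidazole, C[Si](C)(C)n1ccnc1
Why: neutral O-silylation of a secondary alcohol by an N-silylimidazole, chosen because fluoride will later unmask the alkoxide from this labile silyl ether without creating a proton source.

**Step 4**
Reactants: 5 4-(benzyloxy)phenol
Product: 6 4-(benzyloxy)-2,6-dibromophenol
Conditions: NBS (2.05 equiv), i-Pr2NH (10 mol %), CH2Cl2, 0 °C to rt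
Reagents that add atoms: N-bromosuccinimide, O=C1CCC(=O)N1Br
Why: amine-catalysed electrophilic aromatic bromination, which should be selective for both positions ortho to the free phenol (the stronger donor) and supplies one bromine as the silyl precursor and one as the later regiocontrol element.

**Step 5**
Reactants: 6 4-(benzyloxy)-2,6-dibromophenol
Product: 9 4-(benzyloxy)-2-bromo-6-(trimethylsilyl)phenyl trifluoromethanesulfonate, via aryl trimethylsilyl ether 7 (not isolated), via lithium 2-silylphenoxide 8 (not isolated)
Conditions: HMDS, THF, 65 °C, then evaporation; n-BuLi (1.05 equiv), THF, −78 °C; Tf2O, −78 °C to rt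
Reagents that add atoms: hexamethyldisilazane, C[Si](C)(C)N[Si](C)(C)C; trifluoromethanesulfonic anhydride, O=S(=O)(OS(=O)(=O)C(F)(F)F)C(F)(F)F
Why: O-silylation, bromine–lithium exchange at one of the two equivalent bromines and 1,3 O-to-C silyl shift (retro-Brook rearrangement) should give the ortho-silyl phenoxide, which is triflated in the same flask, the standard way from ortho-bromophenols to ortho-silylaryl triflates.

**Step 6**
Reactants: 4 (3S)-N-methoxy-3-(4-methoxyphenyl)-N-methyl-3-[(trimethylsilyl)oxy]propanamide; 9 4-(benzyloxy)-2-bromo-6-(trimethylsilyl)phenyl trifluoromethanesulfonate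
Product: 12 (2S)-7-(benzyloxy)-5-bromo-2-(4-methoxyphenyl)chroman-4-one, via aryne 10 (not isolated), via potassium hemiaminal alkoxide 11 (not isolated)
Conditions: KF (2.5 equiv), 18-crown-6 (2.5 equiv), THF, 0 °C to rt; then 1 M HCl, 0 °C
Reagents that add atoms: none
Why: Proposed new method: fluoride removes the C-silyl group of 9 (loss of triflate gives aryne 10) and the O-silyl group of 4 (alkoxide without any proton source); the alkoxide adds to the aryne carbon meta to bromine, and the aryl anion formed ortho to bromine attacks the tethered N-methoxy-N-methyl amide to give hemiaminal alkoxide 11, which releases the C4 ketone only on acidic work-up. The closest known reaction type is the fluoride-triggered nucleophilic addition/intramolecular acylation of arynes (xanthones from salicylate esters, 2,3-dihydroquinolin-4-ones by aryne insertion into the N–C(O) bond of β-lactams); an aliphatic β-oxido amide as partner is the new element. Ring C closes by 6-exo-trig attack of C4a on the amide carbonyl after intermolecular O1–C8a bond formation. No stereocentre is formed: the C–O bond at C2 stays intact, so the (S) configuration of 4 is carried over with retention, and keeping the ketone masked as 11 prevents base-induced retro-oxa-Michael opening that would racemise C2. The regioselectivity needed (O1 to C8a, acyl to C4a) should be secured by the C5 bromine, whose inductive distortion of the aryne directs nucleophiles to the distal carbon as in 3-haloarynes and 3-alkoxyarynes, outweighing the weak opposing bias of the O7 ether. The tethered six-membered acylation must outrun loss of bromide from the ortho-bromoaryl anion and proton transfer from C3, and the absence of protic species (silyl ether instead of alcohol, THF instead of acetonitrile) is meant to prevent simple O-arylation.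

**Step 7**
Reactants: 12 (2S)-7-(benzyloxy)-5-bromo-2-(4-methoxyphenyl)chroman-4-one
Product: 13 (2S)-7-hydroxy-2-(4-methoxyphenyl)chroman-4-one
Conditions: H2 (1 atm), 10% Pd/C, NaOAc, EtOAc/MeOH, rt
Reagents that add atoms: none
Why: heterogeneous palladium-catalysed hydrogenolysis should cleave the O-benzyl ether and the C5–Br bond in one operation (sodium acetate buffers the HBr), removing protecting group and regiocontrol helper together under near-neutral conditions that leave C2 and the C4 ketone alone.

**Step 8**
Reactants: 13 (2S)-7-hydroxy-2-(4-methoxyphenyl)chroman-4-one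
Product: 14 (2S)-6,8-dibromo-7-hydroxy-2-(4-methoxyphenyl)chroman-4-one
Conditions: NBS (2.05 equiv), DMF, 0 °C
Reagents that add atoms: N-bromosuccinimide, O=C1CCC(=O)N1Br
Why: electrophilic aromatic bromination of the resorcinol-type ring A, whose C6 and C8 are each ortho to the free 7-OH and para or ortho to O1, should be much faster than attack on the 4-methoxyphenyl ring B (one ether donor, para position blocked) or on C3.

**Step 9**
Reactants: 14 (2S)-6,8-dibromo-7-hydroxy-2-(4-methoxyphenyl)chroman-4-one
Product: 15 (2S)-7-hydroxy-2-(4-methoxyphenyl)-6,8-bis(3-methylbut-2-en-1-yl)chroman-4-one (the target flavanone)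
Conditions: tributyl(3-methylbut-2-en-1-yl)stannane (2.6 equiv), Pd(PPh3)4 (10 mol %), DMF, 90 °C
Reagents that add atoms: tributyl(3-methylbut-2-en-1-yl)stannane, CC(C)=CC[Sn](CCCC)(CCCC)CCCC
Why: twofold Stille coupling of the aryl bromides with the allylic stannane, in which reductive elimination from the aryl(allyl)palladium intermediate at the less substituted allyl terminus should give the linear prenyl groups, while the base-free conditions protect the C2 stereocentre.

**Compound list**
1 | ethyl 3-(4-methoxyphenyl)-3-oxopropanoate | CCOC(=O)CC(=O)c1ccc(OC)cc1 | starting material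
2 | ethyl (3S)-3-hydroxy-3-(4-methoxyphenyl)propanoate | COc1ccc([C@@H](O)CC(=O)OCC)cc1 | intermediate
3 | (3S)-3-hydroxy-N-methoxy-3-(4-methoxyphenyl)-N-methylpropanamide | COc1ccc([C@@H](O)CC(=O)N(C)OC)cc1 | intermediate
4 | (3S)-N-methoxy-3-(4-methoxyphenyl)-N-methyl-3-[(trimethylsilyl)oxy]propanamide | COc1ccc([C@@H](O[Si](C)(C)C)CC(=O)N(C)OC)cc1 | intermediate
5 | 4-(benzyloxy)phenol | Oc1ccc(OCc2ccccc2)cc1 | starting material
6 | 4-(benzyloxy)-2,6-dibromophenol | Oc1c(Br)cc(OCc2ccccc2)cc1Br | intermediate
7 | [4-(benzyloxy)-2,6-dibromophenoxy]trimethylsilane | C[Si](C)(C)Oc1c(Br)cc(OCc2ccccc2)cc1Br | intermediate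
8 | lithium 4-(benzyloxy)-2-bromo-6-(trimethylsilyl)phenoxide | [Li+].[O-]c1c(Br)cc(OCc2ccccc2)cc1[Si](C)(C)C | intermediate
9 | 4-(benzyloxy)-2-bromo-6-(trimethylsilyl)phenyl trifluoromethanesulfonate | O=S(=O)(Oc1c(Br)cc(OCc2ccccc2)cc1[Si](C)(C)C)C(F)(F)F | intermediate
10 | 5-(benzyloxy)-3-bromobenzyne (5-(benzyloxy)-3-bromo-1,2-didehydrobenzene) | BrC1=CC(OCc2ccccc2)=CC#C1 | intermediate
11 | potassium (2S)-7-(benzyloxy)-5-bromo-4-[methoxy(methyl)amino]-2-(4-methoxyphenyl)chroman-4-olate (mixture at C4) | [K+].COc1ccc([C@@H]2CC([O-])(N(C)OC)c3c(Br)cc(OCc4ccccc4)cc3O2)cc1 | intermediate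
12 | (2S)-7-(benzyloxy)-5-bromo-2-(4-methoxyphenyl)chroman-4-one | COc1ccc([C@@H]2CC(=O)c3c(Br)cc(OCc4ccccc4)cc3O2)cc1 | intermediate
13 | (2S)-7-hydroxy-2-(4-methoxyphenyl)chroman-4-one | COc1ccc([C@@H]2CC(=O)c3ccc(O)cc3O2)cc1 | intermediate
14 | (2S)-6,8-dibromo-7-hydroxy-2-(4-methoxyphenyl)chroman-4-one | COc1ccc([C@@H]2CC(=O)c3cc(Br)c(O)c(Br)c3O2)cc1 | intermediate
15 | (2S)-7-hydroxy-2-(4-methoxyphenyl)-6,8-bis(3-methylbut-2-en-1-yl)chroman-4-one (the target flavanone) | COc1ccc([C@@H]2CC(=O)c3cc(CC=C(C)C)c(O)c(CC=C(C)C)c3O2)cc1 | target

**Step count**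
Total steps: 9. Longest linear sequence: 7 (steps 1, 2, 3, 6, 7, 8, 9); the aryne precursor branch is steps 4 and 5.

**Steps most likely to fail, with fallbacks**

Step 6 (Proposed new method). What may go wrong: loss of bromide from the ortho-bromoaryl anion (onward aryne formation), proton transfer to the aryl anion giving only the uncyclised aryl ether, or retro-aldol cleavage of the free alkoxide before it meets the aryne. The fallback forms the same two bonds one after the other by known chemistry; it sets out from 4 and comes back at 13. Bromine–lithium exchange on commercial 4-(benzyloxy)-1-bromo-2-fluorobenzene (n-BuLi, THF, −78 °C) would give [4-(benzyloxy)-2-fluorophenyl]lithium F1. F1 adds to the Weinreb amide 4 at −78 °C; a 1 M HCl quench also removes the silyl ether and should give (3S)-1-[4-(benzyloxy)-2-fluorophenyl]-3-hydroxy-3-(4-methoxyphenyl)propan-1-one F2. Intramolecular nucleophilic aromatic substitution of the ketone-activated ortho-fluoride by the C3 alkoxide (NaH, THF, 0 °C to rt) closes ring C with retention at C2 and should give (2S)-7-(benzyloxy)-2-(4-methoxyphenyl)chroman-4-one F3. Hydrogenolysis (H2, Pd/C, EtOAc) then gives 13.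

Step 9. What may go wrong: slow transmetalation of the hindered prenylstannane at the two bromides flanking the phenol, allyl transposition giving 1,1-dimethylallyl isomers, protodebromination, and thermal erosion of configuration at C2. The fallback separates C–C coupling from construction of the trisubstituted alkene; it sets out from 14 and comes back at 15. Twofold Stille coupling with allyltributylstannane (Pd(PPh3)4, DMF, 90 °C), which has no transposition issue, should give (2S)-6,8-diallyl-7-hydroxy-2-(4-methoxyphenyl)chroman-4-one F4. Olefin cross-metathesis of both allyl groups with excess 2-methyl-2-butene (second-generation Grubbs catalyst RuCl2(=CHPh)(SIMes)(PCy3), CH2Cl2, 40 °C) then gives 15.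

Step 7. What may go wrong: hydrogenolysis of the doubly activated benzylic C2–O1 bond or reduction of the C4 ketone competing with debenzylation, and incomplete cleavage of the hindered C5–Br bond. The fallback avoids hydrogenation; it sets out from 12 and comes back at 13. Lewis-acid debenzylation (BCl3, pentamethylbenzene, CH2Cl2, −78 °C; aqueous work-up), which spares the aryl methyl ether, should give (2S)-5-bromo-7-hydroxy-2-(4-methoxyphenyl)chroman-4-one F5. Radical debromination (Bu3SnH, AIBN, toluene, 80 °C) then gives 13.

**Further compounds**
F1 | step 6 | [4-(benzyloxy)-2-fluorophenyl]lithium | [Li]c1ccc(OCc2ccccc2)cc1F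
F2 | step 6 | (3S)-1-[4-(benzyloxy)-2-fluorophenyl]-3-hydroxy-3-(4-methoxyphenyl)propan-1-one | COc1ccc([C@@H](O)CC(=O)c2ccc(OCc3ccccc3)cc2F)cc1
F3 | step 6 | (2S)-7-(benzyloxy)-2-(4-methoxyphenyl)chroman-4-one | COc1ccc([C@@H]2CC(=O)c3ccc(OCc4ccccc4)cc3O2)cc1
F4 | step 9 | (2S)-6,8-diallyl-7-hydroxy-2-(4-methoxyphenyl)chroman-4-one | COc1ccc([C@@H]2CC(=O)c3cc(CC=C)c(O)c(CC=C)c3O2)cc1
F5 | step 7 | (2S)-5-bromo-7-hydroxy-2-(4-methoxyphenyl)chroman-4-one | COc1ccc([C@@H]2CC(=O)c3c(Br)cc(O)cc3O2)cc1
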